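71.5% of the charge of the grey run is still not target at 2.50 d, and the text follows how that remainder shrinks.

| flask | starting material | remark | time |
|---|---|---|---|
| grey | 7.5 mM | run made earlier |  |
| green | 30 mM | run made earlier |  |
| flask | 15 mM |  | 2.5 d |

| run | time / d | target / % | starting material / % |
|---|---|---|---|
| grey | 0.625 | 16.1 | 4.7 |
| grey | 0.833 | 18.4 | 4.1 |
| grey | 1.25 | 20.3 | 4.5 |
| grey | 1.67 | 23.3 | 3.5 |
| grey | 2.50 | 28.5 | 3.9 |
| green | 0.625 | 16.1 | 4.6 |
| green | 0.833 | 16.6 | 4.0 |
| green | 1.25 | 19.8 | 5.2 |
| green | 1.67 | 23.6 | 4.4 |
| green | 2.50 | 28.3 | 3.9 |

(standard deviation of a reading: 0.5 percentage points)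

1. the moment within 2.5 d at which there is most target
2. the amount of target, in percent of the starting material charged, at that time

- the earlier runs were read with a standard deviation of 0.5 percentage points
- a reading or a percentage of target counts all its forms, free or not

1. Starting material is the one reagent charged, so its balance is short: the remainder, the charged c(starting material) minus c(target), counts every other form of the charge.

2. In the grey run the remainder falls from 79.7% at 1.25 d to 71.5% at 2.50 d. Read as an exponential decay, this gives the drain time constant, the time in which the remainder shrinks by the factor e: 11.5 d.

3. Two ways now lead to the green run's target at 2.50 d. One is its reading, 28.3%. The other carries its reading at 1.25 d forward with the grey time constant and gives 28.1%. These come from different runs, and they part by 0.20 percentage points, less than the scatter of 0.5 points, so the time constant is trusted.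

4. The two runs differ in charge by a ratio of 4.00, yet their end readings part by 0.2 points, so the reckoning here puts the flask, charged between them, on the same curve. The window is 0.217 of the time constant, so target in the flask should still be climbing at 2.5 d, at about 28.4%, the mean of the two end readings.

5. The forecast gives 28.4% (27.5% to 29.3%) at 2.5 d (2.35 d to 2.5 d): “Target should therefore be highest at the end of the window.”

6. The flask gives 28.4% at 2.50 d.

    starting material ⇌ intermediate (K = 0.0420, k = 0.0310 /min)
    intermediate → target (k = 0.0270 /min)
    starting material ⇌ dormant form (K = 16.0, k = 0.00700 /min)
    crystals ⇌ target, rate k4*(cs4 - [target]) while solid is left; crystals form when [target] > cs4 (solubility = 2.50 mM, k = 0.710 /min)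

Of the 71.6% of the flask's charge that is not target at that time, the dormant form, the resting state of the charge, holds 67.8%. Starting from this remainder, the time constant of 11.5 d gives 47.2% target at 6.0 d. The neighbour flask left until that time holds 46.1% target.

The data come from a simulation on assumed constants; scatter was added.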